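**Retrosynthetic overview**
1. Feature the strategy rests on: the (1S,2S)-2-hydroxy-2,6,6-trimethylcyclohexane joined by a CH2 to C6 of ring A is an (E)-geranyl group (C1''–C8'', C1'' benzylic) in which C2'' has bonded to C7'' and C3'' has taken up water, with the tertiary OH and the arylmethyl group trans on neighbouring ring carbons.
2. Key disconnection: the C2''–C7'' and C3''–OH bonds, back to 6-geranylluteolin tetraacetate and water; the acetates come off afterwards.
3. Second disconnection: the C6–C1'' bond, back to 6-iodoluteolin tetraacetate and (E)-geranyltributylstannane (from geranyl bromide).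
4. Third disconnection: the C6–I bond, placed ortho to the chelated 5-OH of 7,3',4'-tri-O-MOM-luteolin, which comes from luteolin.
5. Ring order: rings A, C and B are bought with luteolin; the cyclohexane is the only ring made, and it is made last.

Key step: step 7

Remark on the chemistry: the hand of the chiral acid that gives the (1S,2S) ring cannot be predicted with confidence. The (S,S) acid is written; its mirror image, equally available from (R)-BINOL, would be used if the first cyclization showed the opposite sense.
Remark on locants: flavone numbering is used for rings A, C and B (B-ring positions primed); the geranyl carbons carry double primes.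

Step 1
Reactants: 1 geranyl bromide, (2E)-1-bromo-3,7-dimethylocta-2,6-diene
Product: 2 (E)-geranyltributylstannane, tributyl[(2E)-3,7-dimethylocta-2,6-dien-1-yl]stannane
Conditions: Bu3SnH, LiN(i-Pr)2, THF, −78 °C; then 1, −78 → 0 °C
Reagents that add atoms: tributyltin hydride, CCCC[SnH](CCCC)CCCC
Why: SN2 alkylation of the stannyl anion Bu3SnLi at the primary allylic carbon of 1 gives the linear allylstannane and leaves the 2E alkene geometry untouched.

Step 2
Reactants: 3 luteolin, 2-(3,4-dihydroxyphenyl)-5,7-dihydroxy-4H-chromen-4-one
Product: 4 5-hydroxy-7,3',4'-tris(methoxymethoxy)flavone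
Conditions: MOMCl (3.3 equiv), K2CO3, acetone, 0 °C → rt
Reagents that add atoms: chloromethyl methyl ether, COCCl
Why: Williamson ether synthesis alkylates the three acidic, non-chelated phenoxides (O7, O3', O4'), whereas the 5-OH, held in a hydrogen bond to the C4 carbonyl, should stay free.

Step 3
Reactants: 4 5-hydroxy-7,3',4'-tris(methoxymethoxy)flavone
Product: 5 5-hydroxy-6-iodo-7,3',4'-tris(methoxymethoxy)flavone
Conditions: I2 (1.05 equiv), TlOAc (1.1 equiv), CH2Cl2, rt, dark
Reagents that add atoms: iodine, [I][I]
Why: Iodination with I2 and TlOAc is an electrophilic aromatic substitution delivered ortho to a free phenol, and the chelated 5-OH has only one open ortho carbon, C6 (the other is the ring-fusion carbon C4a), while the acetate buffer spares the MOM ethers and the less activated ring B.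

Step 4
Reactants: 5 5-hydroxy-6-iodo-7,3',4'-tris(methoxymethoxy)flavone
Product: 6 6-iodoluteolin, 2-(3,4-dihydroxyphenyl)-5,7-dihydroxy-6-iodo-4H-chromen-4-one
Conditions: HCl (3 M aq)–MeOH 1:4, 50 °C
Reagents that add atoms: none
Why: Acid-catalysed acetal exchange with methanol removes the three MOM groups at a stage where no alkene is present, so the geranyl group never meets acid next to free phenols, and the aryl iodide and the flavone are inert to dilute HCl.

Step 5
Reactants: 6 6-iodoluteolin
Product: 7 6-iodoluteolin 5,7,3',4'-tetraacetate
Conditions: Ac2O, pyridine, 4-(dimethylamino)pyridine (cat.), 40 °C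
Reagents that add atoms: acetic anhydride, CC(=O)OC(C)=O
Why: Nucleophilic catalysis of acyl transfer by 4-(dimethylamino)pyridine esterifies all four phenols, the hindered and chelated 5-OH included, which gives the acyl-masked O5 and O7 that the key step needs.

Step 6
Reactants: 7 6-iodoluteolin 5,7,3',4'-tetraacetate; 2 (E)-geranyltributylstannane
Product: 8 6-geranylluteolin tetraacetate, 6-[(2E)-3,7-dimethylocta-2,6-dien-1-yl]luteolin 5,7,3',4'-tetraacetate
Conditions: Pd(PPh3)4 (5 mol %), toluene, 90 °C
Reagents that add atoms: none
Why: Stille coupling: zerovalent palladium inserts into the C6–I bond, the allylstannane transmetalates and reductive elimination at the unsubstituted allyl terminus should give the linear 6-geranyl compound with the 2''E geometry of 2 carried over, the aryl acetates being inert to these neutral conditions.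

Step 7
Reactants: 8 6-geranylluteolin tetraacetate
Product: 9 6-{[(1S,2S)-2-hydroxy-2,6,6-trimethylcyclohexyl]methyl}luteolin 5,7,3',4'-tetraacetate
Conditions: (S,S)-IDPi acid, HN[P(=NSO2CF3)(O,O'-binaphthyl)]2 built from (S)-3,3'-bis[3,5-bis(trifluoromethyl)phenyl]-BINOL (10 mol %), H2O (5 equiv), (CF3)3COH–CHCl3 1:1, −20 °C
Reagents that add atoms: water, O
Why: Proposed new method: the confined chiral acid protonates C6'' of the terminal 6'',7''-alkene, the C7'' cation held in the chiral ion pair is attacked by C2'' of the 2'',3''-alkene through a chair fold, and water bound in the fluoroalcohol hydrogen-bond network adds to C3'' from the face opposite the forming C2''–C7'' bond before the acid is released. The closest known reactions are enantioselective polyene cyclizations promoted by confined chiral Brønsted acids or by Lewis-acid-assisted chiral Brønsted acids, which end in an internal nucleophile or in proton loss, and squalene–hopene cyclase cyclizations that end in water; a small-molecule, water-terminated monocyclization of this kind has not been shown. The cyclohexane (C2''–C7'') closes in the 6-endo mode with respect to the attacking 2'',3''-alkene. The stereocenter at C2'' (the ring carbon bearing the CH2 to C6) is set by the catalyst, which fixes the face of the alkene that meets C7''; the carbinol center C3'' follows from it by anti addition across the E alkene, which places OH and arylmethyl trans (both equatorial). The step needs protonation of the terminal and not the internal alkene, secured by the more accessible, more electron-rich remote alkene and by the electron-poor acyloxy-substituted arylmethyl group next to the 2'',3''-alkene, and it needs water and not a ring-A oxygen as the terminating nucleophile, secured by acetylation of O5 and O7. Low temperature, excess water and the non-basic counter-anion are meant to hold back proton loss to cyclogeranyl alkenes.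

Step 8
Reactants: 9 6-{[(1S,2S)-2-hydroxy-2,6,6-trimethylcyclohexyl]methyl}luteolin 5,7,3',4'-tetraacetate
Product: 10 target, 2-(3,4-dihydroxyphenyl)-5,7-dihydroxy-6-{[(1S,2S)-2-hydroxy-2,6,6-trimethylcyclohexyl]methyl}-4H-chromen-4-one
Conditions: K2CO3, MeOH, argon, 0 °C → rt; then AcOH
Reagents that add atoms: none
Why: Base-promoted transesterification with methanol cleaves the four aryl acetates, while the tertiary alcohol, the flavone and both stereocenters (no acidic C–H, no ionizing acid) are untouched.

**Compound list**
1 | geranyl bromide, (2E)-1-bromo-3,7-dimethylocta-2,6-diene | CC(C)=CCC/C(C)=C/CBr | starting material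
2 | (E)-geranyltributylstannane | CC(C)=CCC/C(C)=C/C[Sn](CCCC)(CCCC)CCCC | intermediate
3 | luteolin | O=c1cc(-c2ccc(O)c(O)c2)oc2cc(O)cc(O)c12 | starting material
4 | 5-hydroxy-7,3',4'-tris(methoxymethoxy)flavone | COCOc1cc(O)c2c(c1)oc(-c1ccc(OCOC)c(OCOC)c1)cc2=O | intermediate
5 | 5-hydroxy-6-iodo-7,3',4'-tris(methoxymethoxy)flavone | COCOc1cc2oc(-c3ccc(OCOC)c(OCOC)c3)cc(=O)c2c(O)c1I | intermediate
6 | 6-iodoluteolin | Oc1cc2oc(-c3ccc(O)c(O)c3)cc(=O)c2c(O)c1I | intermediate
7 | 6-iodoluteolin 5,7,3',4'-tetraacetate | CC(=O)Oc1cc2oc(-c3ccc(OC(C)=O)c(OC(C)=O)c3)cc(=O)c2c(OC(C)=O)c1I | intermediate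
8 | 6-geranylluteolin tetraacetate (2''E) | CC(C)=CCC/C(C)=C/Cc1c(OC(C)=O)cc2oc(-c3ccc(OC(C)=O)c(OC(C)=O)c3)cc(=O)c2c1OC(C)=O | intermediate
9 | 6-{[(1S,2S)-2-hydroxy-2,6,6-trimethylcyclohexyl]methyl}luteolin tetraacetate | CC1(C)CCC[C@](C)(O)[C@H]1Cc1c(OC(C)=O)cc2oc(-c3ccc(OC(C)=O)c(OC(C)=O)c3)cc(=O)c2c1OC(C)=O | intermediate
10 | 6-{[(1S,2S)-2-hydroxy-2,6,6-trimethylcyclohexyl]methyl}luteolin | CC1(C)CCC[C@](C)(O)[C@H]1Cc1c(O)cc2oc(-c3ccc(O)c(O)c3)cc(=O)c2c1O | target

**Step count and risks**
Total steps: 8. Longest linear sequence: 7 steps (luteolin 3 to target 10, steps 2–8); step 1 is a one-step side branch that joins at step 6.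

Steps most likely to fail:

1. Step 7 (the proposed new method). The cyclized cation may lose a proton to the cyclogeranyl alkenes before water arrives, the ring closure may show poor facial selectivity, the chiral acid may be tied up on the basic pyranone carbonyl, or the internal alkene may be protonated. Fallback with known chemistry, setting out from 8: Hg(OTf)2·PhNMe2 in nitromethane at −20 °C activates the terminal alkene, divalent mercury and C2'' add anti across it and close the same ring, and an aqueous NaCl quench hydrates the tertiary cation to the racemic chloromercurio alcohol F1. Bu3SnH with a trace of AIBN in toluene replaces HgCl by H and should give racemic 9 F2. Preparative chromatography on an amylose-carbamate chiral phase separates the (1S,2S) enantiomer, which is 9, where the route is rejoined.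

2. Step 6. The allyl group may transpose (bond formation at C3'' to the branched isomer), the 2''E alkene may isomerize through the η3-allyl intermediate, or iodine may be lost reductively. Fallback, setting out from 7, with the polarity of the coupling reversed: (Me3Sn)2 and Pd(PPh3)4 in toluene at 100 °C convert the iodide into 6-(trimethylstannyl)luteolin tetraacetate F3. This is coupled with geranyl bromide 1 (Pd2(dba)3, tri(2-furyl)phosphine, THF, 50 °C); the allyl group now enters as an electrophile through a syn-η3-geranylpalladium bromide formed with retention, and the aryl group is delivered to the unsubstituted terminus, which comes back to the route at 8.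

3. Step 3. Site control may erode (iodination para to O5 at C8, or on ring B). Fallback, setting out from 4, with halogenation and cross-coupling replaced by direct C-alkylation: NaH in toluene gives the sodium 5-phenoxide F4 as a tight, chelated ion pair, which geranyl bromide 1 should alkylate at its only ortho carbon (toluene, 60 °C) to 6-geranyl-5-hydroxy-7,3',4'-tris(methoxymethoxy)flavone F5. Brief treatment with HCl in MeOH at room temperature gives 6-geranylluteolin F6, and Ac2O–pyridine with 4-(dimethylamino)pyridine brings the material back to the route at 8.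

**Further compounds**
F1 | step 7 | racemic 6-{[5-(chloromercurio)-2-hydroxy-2,6,6-trimethylcyclohexyl]methyl}luteolin tetraacetate, HgCl cis to the arylmethyl group and trans to OH (one enantiomer drawn) | CC1(C)[C@@H]([Hg]Cl)CC[C@](C)(O)[C@H]1Cc1c(OC(C)=O)cc2oc(-c3ccc(OC(C)=O)c(OC(C)=O)c3)cc(=O)c2c1OC(C)=O
F2 | step 7 | racemic 9, that is 9 together with its (1R,2R) enantiomer (the enantiomer is drawn) | CC1(C)CCC[C@@](C)(O)[C@@H]1Cc1c(OC(C)=O)cc2oc(-c3ccc(OC(C)=O)c(OC(C)=O)c3)cc(=O)c2c1OC(C)=O
F3 | step 6 | 6-(trimethylstannyl)luteolin 5,7,3',4'-tetraacetate | C[Sn](C)(C)c1c(OC(C)=O)cc2oc(-c3ccc(OC(C)=O)c(OC(C)=O)c3)cc(=O)c2c1OC(C)=O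
F4 | step 3 | sodium 5-phenoxide of 4 | [Na+].COCOc1cc([O-])c2c(c1)oc(-c1ccc(OCOC)c(OCOC)c1)cc2=O
F5 | step 3 | 6-geranyl-5-hydroxy-7,3',4'-tris(methoxymethoxy)flavone (2''E) | CC(C)=CCC/C(C)=C/Cc1c(OCOC)cc2oc(-c3ccc(OCOC)c(OCOC)c3)cc(=O)c2c1O
F6 | step 3 | 6-geranylluteolin (2''E) | CC(C)=CCC/C(C)=C/Cc1c(O)cc2oc(-c3ccc(O)c(O)c3)cc(=O)c2c1O
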